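**Retrosynthetic overview**

1. Locants used throughout: nine-membered ring C1–C9 (C1 and C9 ring fusion, C4/C5 oxirane, C8 bears =CH2), cyclobutane C9–C1–C11–C10, side chain C1′(OAc)–C2′–C3′=C4′(CH3)–CH2OAc. The two acetates, the oxirane (peracid on an (E)-C4=C5 alkene), the C8 methylene (from a C8 ketone) and the (Z)-C3′=C4′ alkene (Still–Gennari) are made last.
2. Cyclobutane: an intramolecular crossed [2+2] photocycloaddition of a 2-(allyloxy)cyclohex-2-enone makes C1–C11 and C9–C10 in one operation. The C1′ oxygen is a temporary two-atom tether (C9–O–C1′–C11) that is cut again at C9–O with SmI2.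
3. Enabling feature: the C1′ oxygen lies 1,3 across the four-membered ring from C9, and C9 is α to C8. C8 is a latent ketone that supplies the enone C8(=O)–C9=C1 and makes C9–O reductively cleavable. The six-membered enone ring C8–C9–C1–C2–C3–C4 forces the cis fusion that puts C1–H and C1′ on the same face of the cyclobutane.
4. Nine-membered ring: a cyclopentane C4–C5–C6–C7–C8 is annulated onto the cyclohexanone, and the shared C4–C8 bond is then broken by Grob fragmentation (C8 alkoxide, C5 mesylate). This gives the (E)-C4=C5 alkene and returns the C8 ketone.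
5. Ring order: cyclohexenone (purchased) → cyclobutane and oxygen bridge (step 5) → cyclopentane (step 10) → nine-membered ring (step 12) → oxirane (step 18). The only stereocentre set by reagent control is C1′ (step 3); it controls C1 and C11.

Key step: step 5

Remark: cyclohexane-1,2-dione is taken to react through its enol tautomer (2-hydroxycyclohex-2-en-1-one), and two face-selectivity assumptions are made: electrophiles attack the C4 enolate of the cage ketone from the ring face opposite C10 (steps 6 and 7), and the peracid attacks the outer face of the (E)-C4=C5 alkene (step 18).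

**Route**

Step 1
Reactants: 1 3-[(tert-butyldimethylsilyl)oxy]propanal
Product: 2 rac-5-[(tert-butyldimethylsilyl)oxy]-2-methylpent-1-en-3-ol
Conditions: isopropenylmagnesium bromide, THF, −78 to 0 °C; aq. NH4Cl
Reagents that add atoms: isopropenylmagnesium bromide, C=C(C)[Mg]Br
Why: 1,2-addition of a Grignard reagent to the aldehyde should give the racemic allylic alcohol, whose stereocentre is set in steps 2 and 3.

Step 2
Reactants: 2 racemic allylic alcohol
Product: 3 5-[(tert-butyldimethylsilyl)oxy]-2-methylpent-1-en-3-one
Conditions: Dess–Martin periodinane, NaHCO3, CH2Cl2, 0 °C to rt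
Reagents that add atoms: none
Why: Dess–Martin oxidation of a secondary allylic alcohol is neutral, so the β-silyloxy enone should form without β-elimination.

Step 3
Reactants: 3 enone
Product: 4 (3R)-5-[(tert-butyldimethylsilyl)oxy]-2-methylpent-1-en-3-ol
Conditions: (S)-1-methyl-3,3-diphenyltetrahydro-1H,3H-pyrrolo[1,2-c][1,3,2]oxazaborole (10 mol%), BH3·SMe2, THF, −30 °C
Reagents that add atoms: none
Why: Corey–Bakshi–Shibata reduction, in which the α-branched alkenyl group acts as the large substituent, so that the (S)-catalyst should deliver hydride to give the (R)-carbinol.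

Step 4
Reactants: 4 (3R)-allylic alcohol; 5 cyclohexane-1,2-dione
Product: 6 2-{[(3S)-5-[(tert-butyldimethylsilyl)oxy]-2-methylpent-1-en-3-yl]oxy}cyclohex-2-en-1-one
Conditions: PPh3, diisopropyl azodicarboxylate, THF, 0 °C to rt
Reagents that add atoms: none
Why: Mitsunobu etherification of the acidic enol with SN2 inversion should turn the (R)-carbinol into the (S)-configured allyl vinyl ether, at a temperature too low for Claisen rearrangement.

Step 5
Reactants: 6 (S)-2-(allyloxy)enone
Product: 7 cage ketone (crossed photoadduct)
Conditions: hν (λ = 366 nm), degassed CH2Cl2 (0.01 M), rt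
Reagents that add atoms: none
Why: n→π* excitation and intersystem crossing give the triplet enone, which adds to the tethered 1,1-disubstituted alkene through a triplet 1,4-diradical; the closest known reaction type is the crossed intramolecular [2+2] photocycloaddition of 2-(alk-2-enyloxy)cyclohex-2-enones to 2-oxabicyclo[2.1.1]hexanes. The oxolane ring C1–C9–O–C1′–C11 closes first by a 1,5-closure (C1 to C11, rule of five), and the cyclobutane C9–C1–C11–C10 then closes by recombination of the C9 and C10 radical centres after spin inversion. The six-membered enone ring enforces cis fusion at C9–C1, and because C1′ lies in the oxygen bridge this fixes C1–H syn to C1′ and the C11 methyl syn to C2, which is the relative configuration of C1 and the quaternary C11 in the target; C9 is set as a bridgehead and is re-set in step 16. The absolute sense comes from C1′: minimization of 1,3-allylic strain places C1′–H toward the enone C1–H, so the silyloxyethyl arm points away from the carbocycle. The step needs crossed rather than straight regioselectivity, which the two-atom O–C1′ tether (a 1,5-diene) secures, and facial selectivity, which the C1′ stereocentre secures.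

Step 6
Reactants: 7 cage ketone
Product: 8 anti-aldol adduct
Conditions: c-Hex2BCl, Et3N, Et2O, −78 to 0 °C; acrolein, −78 °C; then MeOH, pH 7 buffer, H2O2, 0 °C
Reagents that add atoms: acrolein, C=CC=O
Why: boron-mediated aldol addition, in which the ketone can enolize only toward C4 (C9 is quaternary), the (E)-enolate should give the anti aldol through a Zimmerman–Traxler chair, and acrolein should add 1,2 from the ring face opposite C10.

Step 7
Reactants: 8 anti-aldol adduct
Product: 9 C4-methyl aldol
Conditions: LiN(i-Pr)2 (2.3 equiv), THF–DMPU, −78 to −40 °C; MeI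
Reagents that add atoms: iodomethane, CI
Why: Fráter–Seebach-type alkylation of the aldolate–enolate dianion, in which iodomethane should enter anti to the vinyl group of the lithium chelate and from the same ring face as in step 6, so that the quaternary C4 carries its methyl anti to C5–OH in the extended chain, as the fragmentation in step 12 requires.

Step 8
Reactants: 9 C4-methyl aldol
Product: 11 C5,C7-diol, via bis(9-BBN) adduct 10 (not isolated)
Conditions: 9-borabicyclo[3.3.1]nonane (2.5 equiv), THF, 0 °C to rt; then H2O2, pH 7 phosphate buffer, 0 °C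
Reagents that add atoms: hydrogen peroxide, OO
Why: hydroboration–oxidation should place boron on the terminal carbon C7 of the monosubstituted alkene, and buffered oxidation without strong base avoids retro-aldol cleavage.

Step 9
Reactants: 11 C5,C7-diol
Product: 12 C7 iodide
Conditions: I2, PPh3, imidazole, CH2Cl2, 0 °C
Reagents that add atoms: iodine, II
Why: Appel-type iodination (Garegg–Samuelsson conditions) should convert the unhindered primary hydroxyl and leave the neopentylic secondary C5–OH untouched.

Step 10
Reactants: 12 C7 iodide
Product: 13 tetracyclic diol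
Conditions: t-BuLi (3.2 equiv), Et2O–pentane, −78 to 0 °C
Reagents that add atoms: none
Why: lithium–iodine exchange is faster than addition of t-BuLi to the hindered, non-enolizable C8 ketone, and the primary alkyllithium should then close the five-membered ring by intramolecular 1,2-addition (anionic Barbier-type cyclization), the three-atom tether allowing only the cis-hydrindane so that C8–OH is set syn to the C4 methyl.

Step 11
Reactants: 13 tetracyclic diol
Product: 14 C5 mesylate
Conditions: MsCl, Et3N, CH2Cl2, −20 °C
Reagents that add atoms: methanesulfonyl chloride, CS(=O)(=O)Cl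
Why: sulfonylation should be selective for the secondary alcohol, since the tertiary C8–OH is too hindered to react.

Step 12
Reactants: 14 C5 mesylate
Product: 15 bridged (E)-cyclononenone
Conditions: KOt-Bu, THF, 0 °C to rt
Reagents that add atoms: none
Why: Grob fragmentation, in which the C8 alkoxide expels the antiperiplanar C5 mesylate with cleavage of the C4–C8 bond; because the mesylate is syn to the C4 methyl on the cyclopentane, the concerted process should be stereospecific for the (E)-C4=C5 alkene and unveil the C8 ketone in the nine-membered ring.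

Step 13
Reactants: 15 bridged (E)-cyclononenone
Product: 16 primary alcohol
Conditions: Bu4NF, AcOH, THF, 0 °C to rt
Reagents that add atoms: none
Why: fluoride-mediated desilylation of the primary silyl ether, buffered with acetic acid so that the ketone is not enolized.

Step 14
Reactants: 16 primary alcohol
Product: 17 aldehyde
Conditions: Dess–Martin periodinane, NaHCO3, CH2Cl2, 0 °C
Reagents that add atoms: none
Why: Dess–Martin oxidation of the primary alcohol should give the β-alkoxy aldehyde without epimerization or elimination.

Step 15
Reactants: 17 aldehyde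
Product: 18 methyl (2Z)-enoate
Conditions: methyl 2-[bis(2,2,2-trifluoroethoxy)phosphoryl]propanoate, KN(SiMe3)2, 18-crown-6, THF, −78 °C
Reagents that add atoms: methyl 2-[bis(2,2,2-trifluoroethoxy)phosphoryl]propanoate, COC(=O)C(C)P(=O)(OCC(F)(F)F)OCC(F)(F)F
Why: the Still–Gennari variant of the Horner–Wadsworth–Emmons reaction should give the (Z)-trisubstituted enoate, and the hindered α-alkoxy ketone should not compete with the aldehyde.

Step 16
Reactants: 18 methyl (2Z)-enoate
Product: 20 trans-fused hydroxy ketone, via cis-fused hydroxy ketone 19 (not isolated)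
Conditions: SmI2 (2.5 equiv), THF–MeOH, −78 °C; then DBU (cat.), CH2Cl2, rt
Reagents that add atoms: none
Why: reduction of an α-alkoxy ketone by SmI2, in which electron transfer to the C8 carbonyl expels the C9 oxygen with release of the oxabicyclo[2.1.1]hexane strain and frees the C1′ hydroxyl, and the C9 stereocentre, first set by protonation of the samarium enolate, should be equilibrated by base to the more stable trans ring fusion.

Step 17
Reactants: 20 trans-fused hydroxy ketone
Product: 21 triene ester
Conditions: Zn, CH2Br2, TiCl4, THF–CH2Cl2, 0 °C to rt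
Reagents that add atoms: dibromomethane, BrCBr
Why: Takai–Lombardo methylenation is non-basic, so C9 should not epimerize, and it should be selective for the ketone over the ester.

Step 18
Reactants: 21 triene ester
Product: 22 (4S,5S)-epoxide
Conditions: mCPBA, NaHCO3, CH2Cl2, −20 to 0 °C
Reagents that add atoms: 3-chloroperoxybenzoic acid, OOC(=O)c1cccc(Cl)c1
Why: Prilezhaev epoxidation, in which the strained endocyclic (E)-trisubstituted alkene should react faster than the exocyclic methylene and the electron-poor enoate, and the peracid should attack the exposed outer face of the ring alkene, setting C4 and C5.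

Step 19
Reactants: 22 (4S,5S)-epoxide
Product: 23 diol
Conditions: i-Bu2AlH (4 equiv), CH2Cl2, −78 °C; aq. potassium sodium tartrate
Reagents that add atoms: none
Why: reduction of the enoate with diisobutylaluminium hydride at low temperature should give the (Z)-allylic alcohol and leave the trisubstituted oxirane intact.

Step 20
Reactants: 23 diol
Product: 24 target diacetate
Conditions: Ac2O, pyridine, DMAP (cat.), CH2Cl2, rt
Reagents that add atoms: acetic anhydride, CC(=O)OC(C)=O
Why: DMAP-catalysed acylation should acetylate both the primary allylic and the hindered secondary hydroxyl.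

**Compound list**

1 | 3-[(tert-butyldimethylsilyl)oxy]propanal | O=CCCO[Si](C)(C)C(C)(C)C | starting material
2 | rac-5-[(tert-butyldimethylsilyl)oxy]-2-methylpent-1-en-3-ol | C=C(C)C(O)CCO[Si](C)(C)C(C)(C)C | intermediate
3 | 5-[(tert-butyldimethylsilyl)oxy]-2-methylpent-1-en-3-one | C=C(C)C(=O)CCO[Si](C)(C)C(C)(C)C | intermediate
4 | (3R)-5-[(tert-butyldimethylsilyl)oxy]-2-methylpent-1-en-3-ol | C=C(C)[C@H](O)CCO[Si](C)(C)C(C)(C)C | intermediate
5 | cyclohexane-1,2-dione | O=C1CCCCC1=O | starting material
6 | 2-{[(3S)-5-[(tert-butyldimethylsilyl)oxy]-2-methylpent-1-en-3-yl]oxy}cyclohex-2-en-1-one | C=C(C)[C@@H](OC1=CCCCC1=O)CCO[Si](C)(C)C(C)(C)C | intermediate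
7 | cage ketone: cyclohexanone (C8=O, C4, C3, C2, C1, C9) cis-fused at C9–C1 to the cyclobutane C9–C1–C11–C10, O–C1′ bridge from C9 to C11 (2-oxabicyclo[2.1.1]hexane), C11 methyl, (1′S) with the 2-(silyloxy)ethyl arm on the C10 side | O=C1CCC[C@H]2[C@]13C[C@]2(C)[C@H](CCO[Si](C)(C)C(C)(C)C)O3 | intermediate
8 | anti-aldol adduct: 7 with a 1-hydroxyprop-2-en-1-yl group at C4, attached on the ring face opposite C10 | O=C1[C@@H]([C@H](O)C=C)CC[C@H]2[C@]13C[C@]2(C)[C@H](CCO[Si](C)(C)C(C)(C)C)O3 | intermediate
9 | C4-methyl aldol: quaternary C4 with methyl on the face opposite C10, C5–OH anti to that methyl in the extended C8–C4–C5–C6 chain | O=C1[C@](C)([C@H](O)C=C)CC[C@H]2[C@]13C[C@]2(C)[C@H](CCO[Si](C)(C)C(C)(C)C)O3 | intermediate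
10 | bis(9-BBN) adduct: 9 with 9-borabicyclo[3.3.1]nonan-9-yl on C7 and on the C5 oxygen | O=C1[C@](C)([C@H](OB4C5CCCC4CCC5)CCB4C5CCCC4CCC5)CC[C@H]2[C@]13C[C@]2(C)[C@H](CCO[Si](C)(C)C(C)(C)C)O3 | intermediate
11 | C5,C7-diol (3-hydroxypropyl carbinol at C4) | O=C1[C@](C)([C@H](O)CCO)CC[C@H]2[C@]13C[C@]2(C)[C@H](CCO[Si](C)(C)C(C)(C)C)O3 | intermediate
12 | C7 iodide | O=C1[C@](C)([C@H](O)CCI)CC[C@H]2[C@]13C[C@]2(C)[C@H](CCO[Si](C)(C)C(C)(C)C)O3 | intermediate
13 | tetracyclic diol: cis-hydrindane (cyclopentane C4–C5–C6–C7–C8 on the cyclohexane) with C8–OH, C4–CH3 and C5–OH all syn, cage as in 7 | O[C@@]12CC[C@@H](O)[C@]1(C)CC[C@H]3[C@]24C[C@]3(C)[C@H](CCO[Si](C)(C)C(C)(C)C)O4 | intermediate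
14 | C5 methanesulfonate of 13 | O[C@@]12CC[C@@H](OS(C)(=O)=O)[C@]1(C)CC[C@H]3[C@]24C[C@]3(C)[C@H](CCO[Si](C)(C)C(C)(C)C)O4 | intermediate
15 | bridged (E)-cyclononenone: nine-membered ring C8(=O)–C7–C6–C5=C4(CH3)–C3–C2–C1–C9 with (4E) alkene, cyclobutane and O–C1′ bridge as in 7 | O=C1CC/C=C(C)/CC[C@H]2[C@]13C[C@]2(C)[C@H](CCO[Si](C)(C)C(C)(C)C)O3 | intermediate
16 | primary alcohol (2-hydroxyethyl arm on C1′) | O=C1CC/C=C(C)/CC[C@H]2[C@]13C[C@]2(C)[C@H](CCO)O3 | intermediate
17 | aldehyde (2-oxoethyl arm on C1′) | O=C1CC/C=C(C)/CC[C@H]2[C@]13C[C@]2(C)[C@H](CC=O)O3 | intermediate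
18 | methyl (2Z)-2-methylbut-2-enoate arm on C1′, bridged (E)-cyclononenone | O=C1CC/C=C(C)/CC[C@H]2[C@]13C[C@]2(C)[C@H](C/C=C(/C)C(=O)OC)O3 | intermediate
19 | cis-fused hydroxy ketone (C9 epimer of 20) | O=C1CC/C=C(C)/CC[C@H]2[C@@H]1C[C@]2(C)[C@@H](O)C/C=C(/C)C(=O)OC | intermediate
20 | trans-fused hydroxy ketone: (1S,9R,11S,1′S), (4E), (Z)-enoate | O=C1CC/C=C(C)/CC[C@H]2[C@H]1C[C@]2(C)[C@@H](O)C/C=C(/C)C(=O)OC | intermediate
21 | triene ester (C8 methylene) | C=C1CC/C=C(C)/CC[C@H]2[C@H]1C[C@]2(C)[C@@H](O)C/C=C(/C)C(=O)OC | intermediate
22 | (4S,5S)-epoxide of 21 | C=C1CC[C@@H]2O[C@@]2(C)CC[C@H]2[C@H]1C[C@]2(C)[C@@H](O)C/C=C(/C)C(=O)OC | intermediate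
23 | diol: C1′–OH and (Z)-allylic CH2OH | C=C1CC[C@@H]2O[C@@]2(C)CC[C@H]2[C@H]1C[C@]2(C)[C@@H](O)C/C=C(/C)CO | intermediate
24 | target diacetate | C=C1CC[C@@H]2O[C@@]2(C)CC[C@H]2[C@H]1C[C@]2(C)[C@H](C/C=C(/C)COC(C)=O)OC(C)=O | target

**Step count and risks**

Total step count: 20. Longest linear sequence: 20 steps (1 to 24); 5 enters at step 4.

Step 5 (key step). The single C1′ stereocentre may not discriminate the two enone faces well enough, and hydrogen transfer from the allylic, oxygen-bearing C1′–H to the excited carbonyl may compete with ring closure. The fallback moves stereocontrol from the substrate to a catalyst. Compound 6 is bound through C8=O and the ether oxygen to a chiral chelating Lewis acid, for example Sc(OTf)3 with a chiral pybox ligand. Only this red-shifted chelate is then excited with visible light, either directly or through Ru(bpy)3(PF6)2 as triplet sensitizer. The ligand is chosen to reinforce the substrate's own bias, and the chelate holds C1′ on the C1 side of the enone. This fallback sets out from 6, returns at 7 and makes no new compound (F0).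

Step 7. The lithium aldolate may undergo retro-aldol cleavage before the second deprotonation, and O-methylation or loss of chelate control may erode the C4 configuration. The fallback replaces the dianion by a protected monoanion. It sets out from 8: silylation (Me3SiCl, imidazole, CH2Cl2) should give the trimethylsilyl ether F1. Its lithium enolate (LiN(i-Pr)2, THF, −78 °C, then MeI) should be methylated from the same ring face under steric control alone, giving the methylated silyl ether F2. Citric acid in MeOH should then remove the trimethylsilyl group without touching the primary tert-butyldimethylsilyl ether, and the route is rejoined at 9.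

Step 4. Attack at the unhindered methylene terminus (SN2′) would give an achiral transposed ether, and partial loss of configuration or C-alkylation of the enol may also occur. The fallback forms the same C–O bond from the enone side with retention. It sets out from 3, which on reduction with the enantiomeric (R)-oxazaborolidine catalyst should give the (3S)-alcohol F4. Commercial cyclohex-2-en-1-one is converted with I2 and pyridine into 2-iodocyclohex-2-en-1-one F3. An Ullmann-type vinylic etherification (CuI, 3,4,7,8-tetramethyl-1,10-phenanthroline, Cs2CO3, toluene, 80 °C, kept below the Claisen threshold) should couple the two with retention at C1′ and return to 6.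

**Further compounds**

F0 | step 5 | none | none
F1 | step 7 | trimethylsilyl ether of 8 | O=C1[C@@H]([C@H](O[Si](C)(C)C)C=C)CC[C@H]2[C@]13C[C@]2(C)[C@H](CCO[Si](C)(C)C(C)(C)C)O3
F2 | step 7 | C4-methylated trimethylsilyl ether (silyl ether of 9) | O=C1[C@](C)([C@H](O[Si](C)(C)C)C=C)CC[C@H]2[C@]13C[C@]2(C)[C@H](CCO[Si](C)(C)C(C)(C)C)O3
F3 | step 4 | 2-iodocyclohex-2-en-1-one | O=C1CCCC=C1I
F4 | step 4 | (3S)-5-[(tert-butyldimethylsilyl)oxy]-2-methylpent-1-en-3-ol | C=C(C)[C@@H](O)CCO[Si](C)(C)C(C)(C)C
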